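**Retrosynthetic overview**

1. Target 40 comes from silyl-protected enone 39, made by Dauben oxidative 1,3-transposition of tertiary allylic alcohol 38; 38 is cut between C5 of the hydroazulene and the ethylene bridge into the alkylcerium from iodide 14 (right half) and enone 35 (left half).
2. Right half 14 comes from ketone 9, in which the oxepane and cyclohexane rings close together in one silyl-triflate-triggered epoxonium cascade of diepoxy enol silane 7; absolute configuration comes from Shi epoxidation of (E)-geranylacetone 1, and the C7 carbinol from equatorial methyl addition.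
3. Left half 35 comes from dienone 30: the seven-membered ring is closed last by ring-closing metathesis on a cis-1,2-disubstituted methylcyclopentene; the tertiary alcohol comes from convex-face epoxidation and hydride opening.
4. The cis ring-fusion pattern comes from a Claisen rearrangement of cis-allylic alcohol 25, which traces back through a stereoretentive Tsuji–Trost alkylation to the esterase desymmetrisation of meso-diacetate 15.
5. Ring order: right half oxepane and cyclohexane in one step; left half cyclopentene (present in 15), then cycloheptenone; the halves are joined once all four rings exist.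

Assumption: 1 is used as the pure E isomer; locants follow azulene numbering (left half) and 1-benzoxepine numbering (right half).

**Right half**

Step 1
Reactants: 1 (E)-geranylacetone
Product: 2 4-[(2R,3R)-3-{2-[(2R)-3,3-dimethyloxiran-2-yl]ethyl}-3-methyloxiran-2-yl]butan-2-one
Conditions: Shi ketone (D-fructose-derived, 0.6 equiv), Oxone (2KHSO5·KHSO4·K2SO4), K2CO3, Bu4NHSO4, MeCN/CH2(OMe)2/aq. Na2B4O7 buffer, 0 °C
Reagents that add atoms: potassium peroxymonosulfate, OOS(=O)(=O)[O-].[K+]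
Why: Shi asymmetric epoxidation: the dioxirane of the fructose-derived ketone epoxidises both trisubstituted alkenes through the spiro transition state and sets the three stereocentres (all R, the first of this branch, about 10:1 dr), while the unactivated methyl ketone is left alone.

Step 2
Reactants: 2 diepoxy ketone; 3 (benzyloxy)acetaldehyde
Product: 4 6-(benzyloxy)-1-[(2R,3R)-3-{2-[(2R)-3,3-dimethyloxiran-2-yl]ethyl}-3-methyloxiran-2-yl]-5-hydroxyhexan-3-one (C5 epimers)
Conditions: LiN(iPr)2, THF, −78 °C; then 3, −78 °C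
Reagents that add atoms: none
Why: kinetic enolisation on the CH3 side followed by a lithium aldol addition installs the two-carbon side-chain precursor; the epoxides are inert at −78 °C and the new carbinol centre is removed in the next step.

Step 3
Reactants: 4 aldol adduct
Product: 6 (4E)-6-(benzyloxy)-1-[(2R,3R)-3-{2-[(2R)-3,3-dimethyloxiran-2-yl]ethyl}-3-methyloxiran-2-yl]hex-4-en-3-one, via secondary mesylate 5 (not isolated)
Conditions: MsCl, Et3N, CH2Cl2, 0 °C → rt
Reagents that add atoms: none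
Why: mesylation and E1cB elimination of the β-hydroxy ketone give the conjugated E enone that defines where the enol silane will sit.

Step 4
Reactants: 6 enone
Product: 7 {[(3Z)-6-(benzyloxy)-1-[(2R,3R)-3-{2-[(2R)-3,3-dimethyloxiran-2-yl]ethyl}-3-methyloxiran-2-yl]hex-3-en-3-yl]oxy}triethylsilane
Conditions: Et3SiH, RhCl(PPh3)3 (2 mol%), THF, 50 °C
Reagents that add atoms: triethylsilane, CC[SiH](CC)CC
Why: rhodium-catalysed 1,4-hydrosilylation gives the enol silane regiospecifically on the side-chain side of the ketone, which deprotonation could not do because both α-positions are CH2; the enol ether geometry does not matter.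

Step 5
Reactants: 7 diepoxy enol silane
Product: 9 (3R,5aR,6R,9aR)-6-[2-(benzyloxy)ethyl]-3-hydroxy-2,2,5a-trimethyloctahydro-1-benzoxepin-7(2H)-one, via trimethylsilyl ether 8 (not isolated)
Conditions: Me3SiOTf (1.1 equiv), 2,6-di-tert-butyl-4-methylpyridine, CH2Cl2, −78 °C; then K2CO3, MeOH, rt
Reagents that add atoms: none
Why: epoxide-opening cascade (tandem oxa- and carbacyclisation): silylation of the terminal epoxide triggers endo attack by the neighbouring epoxide oxygen at the tertiary carbon, and the enol silane opens the resulting epoxonium ion at its tertiary carbon with inversion, so both rings form with a trans fusion while C3 and C9a are carried over from the Shi epoxides; K2CO3/MeOH then removes the silyl ether and equilibrates the α-side chain to equatorial (6R).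

Step 6
Reactants: 9 hydroxy ketone
Product: 10 (3R,5aR,6R,9aR)-6-[2-(benzyloxy)ethyl]-3-[(tert-butyldimethylsilyl)oxy]-2,2,5a-trimethyloctahydro-1-benzoxepin-7(2H)-one
Conditions: t-BuMe2SiOTf, 2,6-lutidine, CH2Cl2, −78 °C
Reagents that add atoms: tert-butyldimethylsilyl triflate, CC(C)(C)[Si](C)(C)OS(=O)(=O)C(F)(F)F
Why: silyl ether formation on the hindered secondary alcohol gives a group that survives every later step, including the chromium oxidation, until the final fluoride treatment.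

Step 7
Reactants: 10 silyl ether ketone
Product: 11 (3R,5aR,6R,7S,9aR)-6-[2-(benzyloxy)ethyl]-3-[(tert-butyldimethylsilyl)oxy]-2,2,5a,7-tetramethyldecahydro-1-benzoxepin-7-ol
Conditions: MeMgBr, CeCl3, THF, −78 → 0 °C
Reagents that add atoms: methylmagnesium bromide, C[Mg]Br
Why: 1,2-addition of the weakly basic organocerium reagent (Imamoto conditions): axial approach is blocked by the syn-axial angular methyl, so methyl enters equatorially and the new tertiary alcohol is axial (7S), without epimerising C6.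

Step 8
Reactants: 11 tertiary alcohol
Product: 12 tert-butyl{[(3R,5aR,6R,7S,9aR)-6-[2-(benzyloxy)ethyl]-2,2,5a,7-tetramethyl-7-[(triethylsilyl)oxy]decahydro-1-benzoxepin-3-yl]oxy}dimethylsilane
Conditions: Et3SiOTf, 2,6-lutidine, CH2Cl2, 0 °C → rt
Reagents that add atoms: triethylsilyl triflate, CC[Si](CC)(CC)OS(=O)(=O)C(F)(F)F
Why: silyl protection of the tertiary alcohol removes the acidic proton and the risk of tetrahydrofuran formation in the iodination and lithiation steps.

Step 9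
Reactants: 12 benzyl ether
Product: 13 2-[(3R,5aR,6R,7S,9aR)-3-[(tert-butyldimethylsilyl)oxy]-2,2,5a,7-tetramethyl-7-[(triethylsilyl)oxy]decahydro-1-benzoxepin-6-yl]ethan-1-ol
Conditions: H2 (1 atm), Pd/C, EtOAc, rt
Reagents that add atoms: none
Why: hydrogenolysis of the benzyl ether; both silyl ethers are stable in ethyl acetate and the molecule has no alkene.

Step 10
Reactants: 13 primary alcohol
Product: 14 tert-butyl{[(3R,5aR,6R,7S,9aR)-6-(2-iodoethyl)-2,2,5a,7-tetramethyl-7-[(triethylsilyl)oxy]decahydro-1-benzoxepin-3-yl]oxy}dimethylsilane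
Conditions: I2, PPh3, imidazole, CH2Cl2, 0 °C → rt
Reagents that add atoms: iodine, [I][I]
Why: Appel-type (Garegg–Samuelsson) iodination: iodide displaces the primary alkoxyphosphonium by SN2 under neutral conditions.

**Left half**

Step 11
Reactants: 15 meso-cis-cyclopent-4-ene-1,3-diyl diacetate
Product: 16 (1R,4S)-4-hydroxycyclopent-2-en-1-yl acetate
Conditions: acetylcholinesterase (an esterase, from electric eel), aq. phosphate buffer pH 7, rt
Reagents that add atoms: none
Why: enzymatic desymmetrisation: the esterase hydrolyses only one of the two enantiotopic acetates of the achiral meso diester, which fixes the absolute configuration of the whole left half (>98% ee).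

Step 12
Reactants: 16 monoacetate; 17 methyl cyanoacetate
Product: 18 methyl 2-cyano-2-[(1R,4S)-4-hydroxycyclopent-2-en-1-yl]acetate (epimers at the exocyclic carbon)
Conditions: 17 (3 equiv), NaH, Pd(PPh3)4 (3 mol%), THF, 0 °C → rt
Reagents that add atoms: none
Why: Tsuji–Trost allylic alkylation: zerovalent palladium ionises the acetate with inversion and the soft cyanoacetate anion attacks the allyl terminus remote from the hydroxyl, anti to palladium, so carbon replaces acetate with net retention, cis to OH.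

Step 13
Reactants: 18 cyano ester
Product: 19 2-[(1R,4S)-4-hydroxycyclopent-2-en-1-yl]acetonitrile
Conditions: LiCl, H2O, DMSO, 130 °C
Reagents that add atoms: none
Why: Krapcho dealkoxycarbonylation removes the ester and its epimeric centre under neutral conditions, leaving a nitrile that tolerates all steps up to the organolithium addition.

Step 14
Reactants: 19 hydroxy nitrile
Product: 21 2-[(1R,4S)-4-hydroxycyclopent-2-en-1-yl]-2-methylpropanenitrile, via monomethyl nitrile 20 (not isolated)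
Conditions: LiN(iPr)2 (3.3 equiv), THF, −78 °C; MeI (2.2 equiv), −78 → 0 °C
Reagents that add atoms: iodomethane, IC
Why: double α-alkylation of the nitrile anion builds the gem-dimethyl quaternary carbon (future C4); C-methylation is far faster than O-methylation of the lithium alkoxide at low temperature.

Step 15
Reactants: 21 allylic alcohol
Product: 22 2-methyl-2-[(1R)-4-oxocyclopent-2-en-1-yl]propanenitrile
Conditions: Dess–Martin periodinane, NaHCO3, CH2Cl2, 0 °C → rt
Reagents that add atoms: none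
Why: Dess–Martin oxidation to the enone under buffered, non-basic conditions that do not touch the γ-stereocentre.

Step 16
Reactants: 22 enone
Product: 23 2-[(1R)-3-iodo-4-oxocyclopent-2-en-1-yl]-2-methylpropanenitrile
Conditions: I2, pyridine, CH2Cl2, rt
Reagents that add atoms: iodine, [I][I]
Why: Johnson α-iodination of the enone (pyridine conjugate addition, iodination of the enolate, elimination) gives the handle for the ring methyl group.

Step 17
Reactants: 23 α-iodo enone
Product: 24 2-methyl-2-[(1R)-3-methyl-4-oxocyclopent-2-en-1-yl]propanenitrile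
Conditions: Me4Sn, Pd2(dba)3 (2.5 mol%), AsPh3, CuI, N-methylpyrrolidone, 70 °C
Reagents that add atoms: tetramethylstannane, C[Sn](C)(C)C
Why: Stille coupling of the α-iodo enone installs the future C1 methyl group without base, so the γ-stereocentre is safe.

Step 18
Reactants: 24 methyl enone
Product: 25 2-[(1R,4S)-4-hydroxy-3-methylcyclopent-2-en-1-yl]-2-methylpropanenitrile
Conditions: NaBH4, CeCl3·7H2O, MeOH, −40 °C
Reagents that add atoms: none
Why: Luche 1,2-reduction: hydride adds to the carbonyl face anti to the bulky cyanopropyl group, giving the cis-allylic alcohol.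

Step 19
Reactants: 25 cis-allylic alcohol
Product: 27 2-methyl-2-[(1R,2R)-3-methyl-2-(2-oxoethyl)cyclopent-3-en-1-yl]propanenitrile, via allyl vinyl ether 26 (not isolated)
Conditions: ethyl vinyl ether, Hg(OAc)2 (0.3 equiv), reflux; then decalin, 180 °C (sealed tube)
Reagents that add atoms: ethyl vinyl ether, CCOC=C
Why: Claisen rearrangement: the [3,3] shift transfers the C–O stereocentre suprafacially to carbon, so the acetaldehyde arm lands on the same face as the cyanopropyl group (cis-1,2, the future ring fusion) and the double bond moves to the methyl-bearing position.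

Step 20
Reactants: 27 aldehyde
Product: 28 2-methyl-2-[(1R,2R)-3-methyl-2-(prop-2-en-1-yl)cyclopent-3-en-1-yl]propanenitrile
Conditions: Ph3PCH3Br, KN(SiMe3)2, THF, −78 → 0 °C
Reagents that add atoms: methyltriphenylphosphonium bromide, C[P+](c1ccccc1)(c1ccccc1)c1ccccc1.[Br-]
Why: Wittig methylenation turns the aldehyde into the allyl group for metathesis; the ring stereocentre is β to the carbonyl and cannot epimerise.

Step 21
Reactants: 28 nitrile
Product: 30 2,4-dimethyl-4-[(1R,2R)-3-methyl-2-(prop-2-en-1-yl)cyclopent-3-en-1-yl]pent-1-en-3-one, via ketimine 29 (not isolated)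
Conditions: 2-bromopropene, t-BuLi (2 equiv), Et2O, −78 °C; then 28, −78 °C → rt; then 1 M HCl, THF, 0 °C → rt
Reagents that add atoms: 2-bromopropene, CC(Br)=C; water, O
Why: organolithium addition to the nitrile stops at the N-lithio ketimine, which cannot add a second equivalent, and acid hydrolysis gives the isopropenyl ketone directly.

Step 22
Reactants: 30 dienone
Product: 31 (3aR,8aR)-1,4,4,6-tetramethyl-3a,4,8,8a-tetrahydroazulen-5(3H)-one
Conditions: second-generation Grubbs catalyst RuCl2(=CHPh)(PCy3)(H2IMes) (5 mol%), toluene, 80 °C, high dilution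
Reagents that add atoms: none
Why: ring-closing metathesis between the allyl group and the isopropenyl ketone closes the seven-membered ring with loss of ethene; the cis arms on the cyclopentene favour closure and the trisubstituted ring alkene is a spectator.

Step 23
Reactants: 31 bicyclic dienone
Product: 32 (1S,2R,3aR,8aR)-1,2-epoxy-1,4,4,6-tetramethyl-2,3,3a,4,8,8a-hexahydroazulen-5(1H)-one
Conditions: mCPBA, NaHCO3, CH2Cl2, 0 °C
Reagents that add atoms: 3-chloroperoxybenzoic acid, OOC(=O)c1cccc(Cl)c1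
Why: Prilezhaev epoxidation is chemoselective for the electron-rich cyclopentene over the enone and occurs on the convex face (the face of the two ring-fusion hydrogens) of the cis-fused bicycle, which places oxygen correctly at C1.

Step 24
Reactants: 32 epoxy enone
Product: 33 (1R,3aR,8aR)-1,4,4,6-tetramethyl-1,2,3,3a,4,5,8,8a-octahydroazulene-1,5-diol (C5 epimers)
Conditions: LiAlH4, THF, 0 °C → reflux
Reagents that add atoms: none
Why: hydride opens the trisubstituted epoxide by SN2 at the secondary carbon, leaving the tertiary alcohol with OH on the convex face and methyl cis to the seven-membered ring (1R), and reduces the enone carbonyl 1,2 to the allylic alcohol.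

Step 25
Reactants: 33 diol
Product: 34 (1R,3aR,8aR)-1-hydroxy-1,4,4,6-tetramethyl-2,3,3a,4,8,8a-hexahydroazulen-5(1H)-one
Conditions: Dess–Martin periodinane, NaHCO3, CH2Cl2, rt
Reagents that add atoms: none
Why: Dess–Martin oxidation restores the enone from the secondary allylic alcohol; the tertiary alcohol cannot be oxidised.

Step 26
Reactants: 34 hydroxy enone
Product: 35 (1R,3aR,8aR)-1,4,4,6-tetramethyl-1-[(triethylsilyl)oxy]-2,3,3a,4,8,8a-hexahydroazulen-5(1H)-one
Conditions: Et3SiOTf, 2,6-lutidine, CH2Cl2, −78 → 0 °C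
Reagents that add atoms: triethylsilyl triflate, CC[Si](CC)(CC)OS(=O)(=O)C(F)(F)F
Why: silyl ether formation masks the tertiary alcohol so that it does not quench the organometallic partner in the fragment union.

**Union and endgame**

Step 27
Reactants: 14 iodide; 35 enone
Product: 38 (1R,3aR,8aR)-5-{2-[(3R,5aR,6R,7S,9aR)-3-[(tert-butyldimethylsilyl)oxy]-2,2,5a,7-tetramethyl-7-[(triethylsilyl)oxy]decahydro-1-benzoxepin-6-yl]ethyl}-1,4,4,6-tetramethyl-1-[(triethylsilyl)oxy]-1,2,3,3a,4,5,8,8a-octahydroazulen-5-ol (C5 epimers), via alkyllithium 36 (not isolated), via alkylcerium dichloride 37 (not isolated)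
Conditions: 14 (1.3 equiv), t-BuLi (2.6 equiv), Et2O, −78 °C; CeCl3, THF, −78 °C; then 35, −78 °C
Reagents that add atoms: none
Why: iodine–lithium exchange, transmetalation to cerium and 1,2-addition (Imamoto conditions) to the enone carbonyl, which has no α-hydrogen on the quaternary side; the organocerium suppresses conjugate addition and γ-deprotonation, and the new carbinol centre is erased in the next step.

Step 28
Reactants: 38 tertiary allylic alcohol
Product: 39 (1R,3aR,8aR)-5-{2-[(3R,5aR,6R,7S,9aR)-3-[(tert-butyldimethylsilyl)oxy]-2,2,5a,7-tetramethyl-7-[(triethylsilyl)oxy]decahydro-1-benzoxepin-6-yl]ethyl}-1,4,4,6-tetramethyl-1-[(triethylsilyl)oxy]-2,3,3a,4,8,8a-hexahydroazulen-7(1H)-one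
Conditions: pyridinium chlorochromate (C5H5NH)[CrO3Cl], 4 Å molecular sieves, CH2Cl2, rt
Reagents that add atoms: pyridinium chlorochromate, [O-][Cr](=O)(=O)Cl.c1cc[nH+]cc1
Why: Dauben–Babler oxidative rearrangement: the chromate ester of the tertiary allylic alcohol undergoes a [3,3] shift and oxidation, giving the transposed tetrasubstituted enone with the side chain on the β-carbon; the silyl ethers shield all other hydroxyls.

Step 29
Reactants: 39 protected enone
Product: 40 (1R,3aR,8aR)-5-{2-[(3R,5aR,6R,7S,9aR)-3,7-dihydroxy-2,2,5a,7-tetramethyldecahydro-1-benzoxepin-6-yl]ethyl}-1-hydroxy-1,4,4,6-tetramethyl-2,3,3a,4,8,8a-hexahydroazulen-7(1H)-one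
Conditions: HF·pyridine, pyridine, THF, 0 °C → rt
Reagents that add atoms: none
Why: global fluoride desilylation frees the three hydroxyls; no stereocentre is touched and none of the alcohols is β to the ketone, so no retro-aldol path exists.

**Compound list**

1 | (5E)-6,10-dimethylundeca-5,9-dien-2-one | CC(=O)CC/C=C(\C)CCC=C(C)C | starting material
2 | 4-[(2R,3R)-3-{2-[(2R)-3,3-dimethyloxiran-2-yl]ethyl}-3-methyloxiran-2-yl]butan-2-one | CC(=O)CC[C@H]1O[C@]1(C)CC[C@H]1OC1(C)C | intermediate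
3 | (benzyloxy)acetaldehyde | O=CCOCc1ccccc1 | starting material
4 | 6-(benzyloxy)-1-[(2R,3R)-3-{2-[(2R)-3,3-dimethyloxiran-2-yl]ethyl}-3-methyloxiran-2-yl]-5-hydroxyhexan-3-one (C5 epimers) | O=C(CC(O)COCc1ccccc1)CC[C@H]1O[C@]1(C)CC[C@H]1OC1(C)C | intermediate
5 | 5-O-methanesulfonate of 4 | O=C(CC(OS(C)(=O)=O)COCc1ccccc1)CC[C@H]1O[C@]1(C)CC[C@H]1OC1(C)C | intermediate
6 | (4E)-6-(benzyloxy)-1-[(2R,3R)-3-{2-[(2R)-3,3-dimethyloxiran-2-yl]ethyl}-3-methyloxiran-2-yl]hex-4-en-3-one | O=C(/C=C/COCc1ccccc1)CC[C@H]1O[C@]1(C)CC[C@H]1OC1(C)C | intermediate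
7 | {[(3Z)-6-(benzyloxy)-1-[(2R,3R)-3-{2-[(2R)-3,3-dimethyloxiran-2-yl]ethyl}-3-methyloxiran-2-yl]hex-3-en-3-yl]oxy}triethylsilane | CC[Si](CC)(CC)O/C(=C\CCOCc1ccccc1)CC[C@H]1O[C@]1(C)CC[C@H]1OC1(C)C | intermediate
8 | (3R,5aR,9aR)-6-[2-(benzyloxy)ethyl]-2,2,5a-trimethyl-3-[(trimethylsilyl)oxy]octahydro-1-benzoxepin-7(2H)-one (C6 epimers) | c1ccccc1COCCC2[C@@]3(C)CC[C@@H](O[Si](C)(C)C)C(C)(C)O[C@@H]3CCC2=O | intermediate
9 | (3R,5aR,6R,9aR)-6-[2-(benzyloxy)ethyl]-3-hydroxy-2,2,5a-trimethyloctahydro-1-benzoxepin-7(2H)-one | c1ccccc1COCC[C@@H]2[C@@]3(C)CC[C@@H](O)C(C)(C)O[C@@H]3CCC2=O | intermediate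
10 | (3R,5aR,6R,9aR)-6-[2-(benzyloxy)ethyl]-3-[(tert-butyldimethylsilyl)oxy]-2,2,5a-trimethyloctahydro-1-benzoxepin-7(2H)-one | c1ccccc1COCC[C@@H]2[C@@]3(C)CC[C@@H](O[Si](C)(C)C(C)(C)C)C(C)(C)O[C@@H]3CCC2=O | intermediate
11 | (3R,5aR,6R,7S,9aR)-6-[2-(benzyloxy)ethyl]-3-[(tert-butyldimethylsilyl)oxy]-2,2,5a,7-tetramethyldecahydro-1-benzoxepin-7-ol | c1ccccc1COCC[C@@H]2[C@@]3(C)CC[C@@H](O[Si](C)(C)C(C)(C)C)C(C)(C)O[C@@H]3CC[C@]2(C)O | intermediate
12 | tert-butyl{[(3R,5aR,6R,7S,9aR)-6-[2-(benzyloxy)ethyl]-2,2,5a,7-tetramethyl-7-[(triethylsilyl)oxy]decahydro-1-benzoxepin-3-yl]oxy}dimethylsilane | c1ccccc1COCC[C@@H]2[C@@]3(C)CC[C@@H](O[Si](C)(C)C(C)(C)C)C(C)(C)O[C@@H]3CC[C@]2(C)O[Si](CC)(CC)CC | intermediate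
13 | 2-[(3R,5aR,6R,7S,9aR)-3-[(tert-butyldimethylsilyl)oxy]-2,2,5a,7-tetramethyl-7-[(triethylsilyl)oxy]decahydro-1-benzoxepin-6-yl]ethan-1-ol | OCC[C@@H]1[C@@]2(C)CC[C@@H](O[Si](C)(C)C(C)(C)C)C(C)(C)O[C@@H]2CC[C@]1(C)O[Si](CC)(CC)CC | intermediate
14 | tert-butyl{[(3R,5aR,6R,7S,9aR)-6-(2-iodoethyl)-2,2,5a,7-tetramethyl-7-[(triethylsilyl)oxy]decahydro-1-benzoxepin-3-yl]oxy}dimethylsilane | ICC[C@@H]1[C@@]2(C)CC[C@@H](O[Si](C)(C)C(C)(C)C)C(C)(C)O[C@@H]2CC[C@]1(C)O[Si](CC)(CC)CC | intermediate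
15 | meso-(1R,3S)-cyclopent-4-ene-1,3-diyl diacetate (cis) | CC(=O)O[C@@H]1C=C[C@H](OC(C)=O)C1 | starting material
16 | (1R,4S)-4-hydroxycyclopent-2-en-1-yl acetate | O[C@@H]1C=C[C@H](OC(C)=O)C1 | intermediate
17 | methyl cyanoacetate | COC(=O)CC#N | starting material
18 | methyl 2-cyano-2-[(1R,4S)-4-hydroxycyclopent-2-en-1-yl]acetate (epimers at C2 of the acetate) | O[C@@H]1C=C[C@H](C(C#N)C(=O)OC)C1 | intermediate
19 | 2-[(1R,4S)-4-hydroxycyclopent-2-en-1-yl]acetonitrile | O[C@@H]1C=C[C@H](CC#N)C1 | intermediate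
20 | 2-[(1R,4S)-4-hydroxycyclopent-2-en-1-yl]propanenitrile (epimers at C2) | O[C@@H]1C=C[C@H](C(C)C#N)C1 | intermediate
21 | 2-[(1R,4S)-4-hydroxycyclopent-2-en-1-yl]-2-methylpropanenitrile | O[C@@H]1C=C[C@H](C(C)(C)C#N)C1 | intermediate
22 | 2-methyl-2-[(1R)-4-oxocyclopent-2-en-1-yl]propanenitrile | O=C1C=C[C@H](C(C)(C)C#N)C1 | intermediate
23 | 2-[(1R)-3-iodo-4-oxocyclopent-2-en-1-yl]-2-methylpropanenitrile | O=C1C(I)=C[C@H](C(C)(C)C#N)C1 | intermediate
24 | 2-methyl-2-[(1R)-3-methyl-4-oxocyclopent-2-en-1-yl]propanenitrile | O=C1C(C)=C[C@H](C(C)(C)C#N)C1 | intermediate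
25 | 2-[(1R,4S)-4-hydroxy-3-methylcyclopent-2-en-1-yl]-2-methylpropanenitrile | O[C@@H]1C(C)=C[C@H](C(C)(C)C#N)C1 | intermediate
26 | 2-[(1R,4S)-4-(ethenyloxy)-3-methylcyclopent-2-en-1-yl]-2-methylpropanenitrile | C=CO[C@@H]1C(C)=C[C@H](C(C)(C)C#N)C1 | intermediate
27 | 2-methyl-2-[(1R,2R)-3-methyl-2-(2-oxoethyl)cyclopent-3-en-1-yl]propanenitrile | CC1=CC[C@@H](C(C)(C)C#N)[C@H]1CC=O | intermediate
28 | 2-methyl-2-[(1R,2R)-3-methyl-2-(prop-2-en-1-yl)cyclopent-3-en-1-yl]propanenitrile | CC1=CC[C@@H](C(C)(C)C#N)[C@H]1CC=C | intermediate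
29 | 2,4-dimethyl-4-[(1R,2R)-3-methyl-2-(prop-2-en-1-yl)cyclopent-3-en-1-yl]pent-1-en-3-imine | CC1=CC[C@@H](C(C)(C)C(=N)C(C)=C)[C@H]1CC=C | intermediate
30 | 2,4-dimethyl-4-[(1R,2R)-3-methyl-2-(prop-2-en-1-yl)cyclopent-3-en-1-yl]pent-1-en-3-one | CC1=CC[C@@H](C(C)(C)C(=O)C(C)=C)[C@H]1CC=C | intermediate
31 | (3aR,8aR)-1,4,4,6-tetramethyl-3a,4,8,8a-tetrahydroazulen-5(3H)-one | CC1=CC[C@@H]2[C@H]1CC=C(C)C(=O)C2(C)C | intermediate
32 | (1S,2R,3aR,8aR)-1,2-epoxy-1,4,4,6-tetramethyl-2,3,3a,4,8,8a-hexahydroazulen-5(1H)-one | C[C@@]12O[C@@H]1C[C@@H]1[C@H]2CC=C(C)C(=O)C1(C)C | intermediate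
33 | (1R,3aR,8aR)-1,4,4,6-tetramethyl-1,2,3,3a,4,5,8,8a-octahydroazulene-1,5-diol (C5 epimers) | C[C@@]1(O)CC[C@@H]2[C@H]1CC=C(C)C(O)C2(C)C | intermediate
34 | (1R,3aR,8aR)-1-hydroxy-1,4,4,6-tetramethyl-2,3,3a,4,8,8a-hexahydroazulen-5(1H)-one | C[C@@]1(O)CC[C@@H]2[C@H]1CC=C(C)C(=O)C2(C)C | intermediate
35 | (1R,3aR,8aR)-1,4,4,6-tetramethyl-1-[(triethylsilyl)oxy]-2,3,3a,4,8,8a-hexahydroazulen-5(1H)-one | C[C@@]1(O[Si](CC)(CC)CC)CC[C@@H]2[C@H]1CC=C(C)C(=O)C2(C)C | intermediate
36 | alkyllithium from 14 (Li in place of I) | [Li]CC[C@@H]1[C@@]2(C)CC[C@@H](O[Si](C)(C)C(C)(C)C)C(C)(C)O[C@@H]2CC[C@]1(C)O[Si](CC)(CC)CC | intermediate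
37 | alkylcerium dichloride from 36 (CeCl2 in place of Li) | Cl[Ce](Cl)CC[C@@H]1[C@@]2(C)CC[C@@H](O[Si](C)(C)C(C)(C)C)C(C)(C)O[C@@H]2CC[C@]1(C)O[Si](CC)(CC)CC | intermediate
38 | (1R,3aR,8aR)-5-{2-[(3R,5aR,6R,7S,9aR)-3-[(tert-butyldimethylsilyl)oxy]-2,2,5a,7-tetramethyl-7-[(triethylsilyl)oxy]decahydro-1-benzoxepin-6-yl]ethyl}-1,4,4,6-tetramethyl-1-[(triethylsilyl)oxy]-1,2,3,3a,4,5,8,8a-octahydroazulen-5-ol (C5 epimers) | C[C@@]1(O[Si](CC)(CC)CC)CC[C@@H]2[C@H]1CC=C(C)C(O)(CC[C@@H]3[C@@]4(C)CC[C@@H](O[Si](C)(C)C(C)(C)C)C(C)(C)O[C@@H]4CC[C@]3(C)O[Si](CC)(CC)CC)C2(C)C | intermediate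
39 | (1R,3aR,8aR)-5-{2-[(3R,5aR,6R,7S,9aR)-3-[(tert-butyldimethylsilyl)oxy]-2,2,5a,7-tetramethyl-7-[(triethylsilyl)oxy]decahydro-1-benzoxepin-6-yl]ethyl}-1,4,4,6-tetramethyl-1-[(triethylsilyl)oxy]-2,3,3a,4,8,8a-hexahydroazulen-7(1H)-one | C[C@@]1(O[Si](CC)(CC)CC)CC[C@@H]2[C@H]1CC(=O)C(C)=C(CC[C@@H]3[C@@]4(C)CC[C@@H](O[Si](C)(C)C(C)(C)C)C(C)(C)O[C@@H]4CC[C@]3(C)O[Si](CC)(CC)CC)C2(C)C | intermediate
40 | (1R,3aR,8aR)-5-{2-[(3R,5aR,6R,7S,9aR)-3,7-dihydroxy-2,2,5a,7-tetramethyldecahydro-1-benzoxepin-6-yl]ethyl}-1-hydroxy-1,4,4,6-tetramethyl-2,3,3a,4,8,8a-hexahydroazulen-7(1H)-one | C[C@@]1(O)CC[C@@H]2[C@H]1CC(=O)C(C)=C(CC[C@@H]3[C@@]4(C)CC[C@@H](O)C(C)(C)O[C@@H]4CC[C@]3(C)O)C2(C)C | target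

**Totals**

Total step count: 29. Longest linear sequence: 19 steps (steps 11–26, then 27–29); the right half is 10 steps before the union.

**Three steps most likely to fail, with fallbacks**

Step 5 (epoxonium cascade). The enol silane may hydrolyse or terminate poorly, and the yield of such cascades is moderate at best. The fallback sets out from enone 6 and swaps the terminator for an allylsilane. Conjugate reduction of 6 with LiBH(s-Bu)3 and trapping of the enolate with N-phenyltriflimide gives the (3Z)-enol triflate F1. Coupling of F1 with Me3SiCH2MgCl under Pd(PPh3)4 gives the 2-substituted allylsilane F2, a more nucleophilic and water-stable π-terminator. The same Me3SiOTf treatment followed by K2CO3/MeOH gives the 7-methylidene bicycle F3. Ozonolysis of F3 (O3, then Me2S) and brief K2CO3/MeOH equilibration return the route at hydroxy ketone 9.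

Step 19 (Claisen rearrangement onto the hindered face). The vinyl ether may eliminate instead of rearranging, because the new bond forms next to the quaternary carbon. The fallback sets out from alcohol 25 and replaces the sigmatropic step by a copper-mediated substitution. A Mitsunobu reaction with picolinic acid (PPh3, diisopropyl azodicarboxylate) inverts the carbinol and gives the trans-picolinate F4. Allylmagnesium bromide with CuBr·SMe2 then substitutes F4 in the anti SN2' sense, which delivers the allyl group cis to the cyanopropyl group and shifts the alkene to the methyl-bearing position. This returns the route at alkene 28 and skips 27.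

Step 27 (addition of a complex organometallic to a hindered enone). If the 1,2-addition stalls, the fallback forms the same C–C bond by cross-coupling. It sets out from enone 35 and iodide 14 and returns at target 40.
- Copper-catalysed conjugate borylation of 35 (B2pin2, CuCl, NaOt-Bu, MeOH) gives the β-boryl ketone F5, and NaBO3 oxidation gives the β-hydroxy ketone F6.
- Et3SiOTf/2,6-lutidine gives the bis-silyl ether F7.
- KN(SiMe3)2 and N-phenyltriflimide give the enol triflate F8; only one regioisomer is possible because the other α-carbon is quaternary.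
- Iodide 14 is converted through alkyllithium 36 and B-methoxy-9-borabicyclo[3.3.1]nonane into the B-alkyl borane F9.
- B-alkyl Suzuki–Miyaura coupling of F9 with F8 (PdCl2(dppf), AsPh3, Cs2CO3, DMF/THF/H2O) gives the coupled tetrasilyl ether F10.
- HF·pyridine gives the tetraol F11, and MnO2 oxidises only its allylic secondary alcohol to give 40.

**Further compounds**

F1 | step 5 | (3Z)-6-(benzyloxy)-1-[(2R,3R)-3-{2-[(2R)-3,3-dimethyloxiran-2-yl]ethyl}-3-methyloxiran-2-yl]hex-3-en-3-yl trifluoromethanesulfonate | FC(F)(F)S(=O)(=O)O/C(=C\CCOCc1ccccc1)CC[C@H]1O[C@]1(C)CC[C@H]1OC1(C)C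
F2 | step 5 | [(2Z)-5-(benzyloxy)-2-{2-[(2R,3R)-3-{2-[(2R)-3,3-dimethyloxiran-2-yl]ethyl}-3-methyloxiran-2-yl]ethyl}pent-2-en-1-yl]trimethylsilane | C[Si](C)(C)C/C(=C\CCOCc1ccccc1)CC[C@H]1O[C@]1(C)CC[C@H]1OC1(C)C
F3 | step 5 | (3R,5aR,9aR)-6-[2-(benzyloxy)ethyl]-2,2,5a-trimethyl-7-methylidenedecahydro-1-benzoxepin-3-ol (C6 epimers) | c1ccccc1COCCC2[C@@]3(C)CC[C@@H](O)C(C)(C)O[C@@H]3CCC2=C
F4 | step 19 | (1R,4R)-4-(2-cyanopropan-2-yl)-2-methylcyclopent-2-en-1-yl pyridine-2-carboxylate | O=C(O[C@H]1C(C)=C[C@H](C(C)(C)C#N)C1)c1ccccn1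
F5 | step 27 | (1R,3aR,8aR)-1,4,4,6-tetramethyl-7-(4,4,5,5-tetramethyl-1,3,2-dioxaborolan-2-yl)-1-[(triethylsilyl)oxy]octahydroazulen-5(1H)-one (C6 and C7 epimers) | C[C@@]1(O[Si](CC)(CC)CC)CC[C@@H]2[C@H]1CC(B3OC(C)(C)C(C)(C)O3)C(C)C(=O)C2(C)C
F6 | step 27 | (1R,3aR,8aR)-7-hydroxy-1,4,4,6-tetramethyl-1-[(triethylsilyl)oxy]octahydroazulen-5(1H)-one (C6 and C7 epimers) | C[C@@]1(O[Si](CC)(CC)CC)CC[C@@H]2[C@H]1CC(O)C(C)C(=O)C2(C)C
F7 | step 27 | (1R,3aR,8aR)-1,4,4,6-tetramethyl-1,7-bis[(triethylsilyl)oxy]octahydroazulen-5(1H)-one (C6 and C7 epimers) | C[C@@]1(O[Si](CC)(CC)CC)CC[C@@H]2[C@H]1CC(O[Si](CC)(CC)CC)C(C)C(=O)C2(C)C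
F8 | step 27 | (1R,3aR,8aR)-1,4,4,6-tetramethyl-1,7-bis[(triethylsilyl)oxy]-1,2,3,3a,4,7,8,8a-octahydroazulen-5-yl trifluoromethanesulfonate (C7 epimers) | C[C@@]1(O[Si](CC)(CC)CC)CC[C@@H]2[C@H]1CC(O[Si](CC)(CC)CC)C(C)=C(OS(=O)(=O)C(F)(F)F)C2(C)C
F9 | step 27 | 9-{2-[(3R,5aR,6R,7S,9aR)-3-[(tert-butyldimethylsilyl)oxy]-2,2,5a,7-tetramethyl-7-[(triethylsilyl)oxy]decahydro-1-benzoxepin-6-yl]ethyl}-9-borabicyclo[3.3.1]nonane | B1(CC[C@@H]3[C@@]4(C)CC[C@@H](O[Si](C)(C)C(C)(C)C)C(C)(C)O[C@@H]4CC[C@]3(C)O[Si](CC)(CC)CC)C2CCCC1CCC2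
F10 | step 27 | 1,7-bis(triethylsilyl) 3'-(tert-butyldimethylsilyl) 7'-(triethylsilyl) ether of F11 (C7 epimers) | C[C@@]1(O[Si](CC)(CC)CC)CC[C@@H]2[C@H]1CC(O[Si](CC)(CC)CC)C(C)=C(CC[C@@H]3[C@@]4(C)CC[C@@H](O[Si](C)(C)C(C)(C)C)C(C)(C)O[C@@H]4CC[C@]3(C)O[Si](CC)(CC)CC)C2(C)C
F11 | step 27 | (1R,3aR,8aR)-5-{2-[(3R,5aR,6R,7S,9aR)-3,7-dihydroxy-2,2,5a,7-tetramethyldecahydro-1-benzoxepin-6-yl]ethyl}-1,4,4,6-tetramethyl-1,2,3,3a,4,7,8,8a-octahydroazulene-1,7-diol (C7 epimers) | C[C@@]1(O)CC[C@@H]2[C@H]1CC(O)C(C)=C(CC[C@@H]3[C@@]4(C)CC[C@@H](O)C(C)(C)O[C@@H]4CC[C@]3(C)O)C2(C)C
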